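**Plan**

- The retrosynthesis first cuts the depside ester bond between the ring A carbonyl carbon and O4 of ring B. Both halves then reduce to one benzoate, benzyl 4-hydroxy-2-methoxy-6-pentylbenzoate.
- In that benzoate the ring bonds C3–C4 and C5–C6 are cut. C6 (pentyl), C1 (carboxyl), C2 (OMe) and C3 (H) are C6, C5, C4 and C3 of a 2-pyrone, so only C4 (O) and C5 (H) must come from a bis(silyl) ketene acetal.
- The pyrone is cut at O1–C2 and C4–C5 back to benzyl 3-oxooctanoate and malonyl dichloride.
- Forward: keto ester, 4-hydroxypyrone, 4-methoxypyrone, then the arene (cycloaddition, loss of CO2 and silanol). One portion stays as the ring B phenol, the other is O-benzylated and saponified to the ring A acid. Esterification and one hydrogenolysis of both benzyl groups finish the route.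
- The target has no stereocentre. The two bridgehead centres of the transient cycloadduct vanish on aromatization.

Key step: step 5

Remark: locants in both rings follow benzoate numbering (C1 carboxyl carbon, C2 OMe, C4 oxygen, C6 pentyl); LiN(iPr)2 is taken as a commercial solution.

**Route**

Step 1
Reactants: 1 methyl 3-oxooctanoate; 2 benzyl alcohol
Product: 3 benzyl 3-oxooctanoate
Conditions: BnOH (1.5 equiv), DMAP (cat.), toluene, reflux, MeOH distilled off
Reagents that add atoms: none
Why: Transesterification of a beta-keto ester is facile (acylketene or acyl-DMAP pathway) and is driven by removal of methanol, and the benzyl ester allows the acid to be unmasked at the end without base.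

Step 2
Reactants: 3 benzyl 3-oxooctanoate; 4 malonyl dichloride
Product: 6 benzyl 4-hydroxy-2-oxo-6-pentyl-2H-pyran-5-carboxylate, via C-acylated acid chloride 5 (not isolated)
Conditions: malonyl dichloride (1.0 equiv), CH2Cl2 (concentrated), rt to 40 °C, slow N2 stream
Reagents that add atoms: none
Why: Condensation of a beta-keto ester with malonyl dichloride (C-acylation at the activated methylene, then lactonization through the ketone enol oxygen) is a known entry to 6-alkyl-4-hydroxy-2-pyrone-5-carboxylates and puts the ester at C5 and the pentyl group at C6.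

Step 3
Reactants: 6 benzyl 4-hydroxy-2-oxo-6-pentyl-2H-pyran-5-carboxylate
Product: 7 benzyl 4-methoxy-2-oxo-6-pentyl-2H-pyran-5-carboxylate
Conditions: Me2SO4 (1.2 equiv), K2CO3, acetone, reflux
Reagents that add atoms: dimethyl sulfate, COS(=O)(=O)OC
Why: O-Alkylation of the vinylogous acid (Williamson type) with a hard methylating agent and K2CO3 should favour the 4-methoxy-2-pyrone over C3-methylation and over the 2-methoxy-4-pyranone isomer, as is usual for 4-hydroxy-2-pyrones.

Step 4
Reactants: 8 trimethylsilyl acetate
Product: 10 1,1-bis(trimethylsilyloxy)ethene, via lithium enolate 9 (not isolated)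
Conditions: LiN(iPr)2 (1.05 equiv), THF, −78 °C; Me3SiCl, −78 °C to rt; distillation
Reagents that add atoms: chlorotrimethylsilane, C[Si](C)(C)Cl
Why: Kinetic enolization of the silyl ester and O-silylation of the enolate by the hard silicon electrophile is the standard preparation of bis(silyl) ketene acetals.

Step 5
Reactants: 7 benzyl 4-methoxy-2-oxo-6-pentyl-2H-pyran-5-carboxylate; 10 1,1-bis(trimethylsilyloxy)ethene
Product: 14 benzyl 4-hydroxy-2-methoxy-6-pentylbenzoate, via bridged lactone cycloadduct 11 (not isolated), via cyclohexadiene ketal 12 (not isolated), via aryl trimethylsilyl ether 13 (not isolated)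
Conditions: 10 (4 equiv), toluene, 120 °C, sealed tube, Ar; then 1 M HCl, THF, rt
Reagents that add atoms: none
Why: The electron-rich methylene carbon of 10 adds to C6 of 7, which is beta to the C5 ester and delta to the lactone carbonyl, and the acetal carbon then bonds to the enolate-like C3, so the new six-membered carbocycle closes in a (4+2) mode across C3 and C6 of the pyrone diene (concerted but asynchronous, or stepwise through a zwitterion) to give the bridged lactone 11. Cycloreversion of 11 expels carbon dioxide, the cyclohexadiene ketal 12 aromatizes by 1,2-elimination of trimethylsilanol, and the labile aryl silyl ether 13 is hydrolysed on acidic work-up. The closest known reaction type is the inverse-electron-demand Diels–Alder reaction of alkyl 2-pyrone-5-carboxylates with ketene acetals, which gives 4-alkoxybenzoates by the same sequence; 7 is a more electron-rich and more hindered member of that class, so heat and an excess of 10 are planned. The two bridgehead stereocentres of 11 form as a racemate and are erased on aromatization, so no stereocontrol is required. The selectivity needed is regiochemical: the C5 ester makes C6 the electrophilic terminus, which places the new oxygen para to the ester, and since both acetal oxygens carry the same silyl group either elimination gives the same arene. The methyl ether therefore comes from the pyrone and the free phenol from the dienophile, which differentiates O2 from O4 without protecting-group work.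

Step 6
Reactants: 14 benzyl 4-hydroxy-2-methoxy-6-pentylbenzoate (about half of the material)
Product: 15 benzyl 4-(benzyloxy)-2-methoxy-6-pentylbenzoate
Conditions: BnBr (1.2 equiv), K2CO3, DMF, rt to 50 °C
Reagents that add atoms: benzyl bromide, BrCc1ccccc1
Why: Williamson etherification of the acidic phenol para to the ester is reliable, and the benzyl ether survives base and trifluoroacetic anhydride and leaves in the final hydrogenolysis.

Step 7
Reactants: 15 benzyl 4-(benzyloxy)-2-methoxy-6-pentylbenzoate
Product: 17 4-(benzyloxy)-2-methoxy-6-pentylbenzoic acid, via potassium carboxylate 16 (not isolated)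
Conditions: KOH (excess), DMSO/H2O 4:1, 90 °C; then cold 1 M HCl to pH 2
Reagents that add atoms: potassium hydroxide, [K+].[OH-]
Why: Saponification with poorly solvated hydroxide in aqueous DMSO is the established way to hydrolyse di-ortho-substituted benzoates, the ethers are inert to base, and cold acidification should avoid decarboxylation of the electron-rich acid.

Step 8
Reactants: 17 4-(benzyloxy)-2-methoxy-6-pentylbenzoic acid; 14 benzyl 4-hydroxy-2-methoxy-6-pentylbenzoate (second portion)
Product: 19 benzyl 4-{[4-(benzyloxy)-2-methoxy-6-pentylbenzoyl]oxy}-2-methoxy-6-pentylbenzoate, via mixed trifluoroacetic anhydride 18 (not isolated)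
Conditions: (CF3CO)2O (2 equiv), toluene, 0 °C to rt
Reagents that add atoms: none
Why: Mixed-anhydride esterification: the trifluoroacetic mixed anhydride of the electron-rich, di-ortho-substituted acid ionizes readily towards an acylium ion, which is captured by the only free hydroxyl present (the C4 phenol of 14), the classical method for hindered depside esters.

Step 9
Reactants: 19 benzyl 4-{[4-(benzyloxy)-2-methoxy-6-pentylbenzoyl]oxy}-2-methoxy-6-pentylbenzoate
Product: 20 4-O-demethylplanaic acid
Conditions: H2 (1 atm), 10% Pd/C, EtOAc, rt
Reagents that add atoms: none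
Why: Catalytic hydrogenolysis should cleave the benzyl ester and the benzyl aryl ether in one neutral operation that leaves the depside aryl ester, the methyl ethers and both arenes untouched.

**Compound list**

1 | methyl 3-oxooctanoate | CCCCCC(=O)CC(=O)OC | starting material
2 | benzyl alcohol | OCc1ccccc1 | starting material
3 | benzyl 3-oxooctanoate | CCCCCC(=O)CC(=O)OCc1ccccc1 | intermediate
4 | malonyl dichloride | O=C(Cl)CC(=O)Cl | starting material
5 | benzyl 2-(3-chloro-3-oxopropanoyl)-3-oxooctanoate (racemic, freely enolizing; not isolated) | CCCCCC(=O)C(C(=O)CC(=O)Cl)C(=O)OCc1ccccc1 | intermediate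
6 | benzyl 4-hydroxy-2-oxo-6-pentyl-2H-pyran-5-carboxylate | CCCCCC1=C(C(=O)OCc2ccccc2)C(O)=CC(=O)O1 | intermediate
7 | benzyl 4-methoxy-2-oxo-6-pentyl-2H-pyran-5-carboxylate | CCCCCC1=C(C(=O)OCc2ccccc2)C(OC)=CC(=O)O1 | intermediate
8 | trimethylsilyl acetate | CC(=O)O[Si](C)(C)C | starting material
9 | lithium 1-(trimethylsilyloxy)ethenolate (not isolated) | [Li+].[O-]C(=C)O[Si](C)(C)C | intermediate
10 | 1,1-bis(trimethylsilyloxy)ethene | C=C(O[Si](C)(C)C)O[Si](C)(C)C | intermediate
11 | benzyl 5-methoxy-3-oxo-1-pentyl-8,8-bis(trimethylsilyloxy)-2-oxabicyclo[2.2.2]oct-5-ene-6-carboxylate (racemic, bridgeheads tied by the bicycle, one enantiomer drawn; not isolated) | CCCCC[C@]12CC(O[Si](C)(C)C)(O[Si](C)(C)C)[C@H](C(=O)O1)C(OC)=C2C(=O)OCc1ccccc1 | intermediate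
12 | benzyl 6-methoxy-2-pentyl-4,4-bis(trimethylsilyloxy)cyclohexa-1,5-diene-1-carboxylate (not isolated) | CCCCCC1=C(C(=O)OCc2ccccc2)C(OC)=CC(O[Si](C)(C)C)(O[Si](C)(C)C)C1 | intermediate
13 | benzyl 2-methoxy-6-pentyl-4-(trimethylsilyloxy)benzoate (not isolated) | CCCCCc1cc(O[Si](C)(C)C)cc(OC)c1C(=O)OCc1ccccc1 | intermediate
14 | benzyl 4-hydroxy-2-methoxy-6-pentylbenzoate | CCCCCc1cc(O)cc(OC)c1C(=O)OCc1ccccc1 | intermediate
15 | benzyl 4-(benzyloxy)-2-methoxy-6-pentylbenzoate | CCCCCc1cc(OCc2ccccc2)cc(OC)c1C(=O)OCc1ccccc1 | intermediate
16 | potassium 4-(benzyloxy)-2-methoxy-6-pentylbenzoate (not isolated) | CCCCCc1cc(OCc2ccccc2)cc(OC)c1C(=O)[O-].[K+] | intermediate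
17 | 4-(benzyloxy)-2-methoxy-6-pentylbenzoic acid | CCCCCc1cc(OCc2ccccc2)cc(OC)c1C(=O)O | intermediate
18 | 4-(benzyloxy)-2-methoxy-6-pentylbenzoic trifluoroacetic anhydride (not isolated) | CCCCCc1cc(OCc2ccccc2)cc(OC)c1C(=O)OC(=O)C(F)(F)F | intermediate
19 | benzyl 4-{[4-(benzyloxy)-2-methoxy-6-pentylbenzoyl]oxy}-2-methoxy-6-pentylbenzoate | CCCCCc1cc(OC(=O)c2c(CCCCC)cc(OCc3ccccc3)cc2OC)cc(OC)c1C(=O)OCc1ccccc1 | intermediate
20 | 4-O-demethylplanaic acid, 4-[(4-hydroxy-2-methoxy-6-pentylbenzoyl)oxy]-2-methoxy-6-pentylbenzoic acid | CCCCCc1cc(OC(=O)c2c(CCCCC)cc(O)cc2OC)cc(OC)c1C(=O)O | target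

**Step count**

Total: 9 steps. Longest linear sequence: 8 steps (1, 2, 3, 5, 6, 7, 8, 9); step 4 is a one-step side branch.

**Steps most likely to fail**

Step 5. The 4-methoxy group raises the acceptor orbital of the pyrone and the 6-pentyl group crowds the carbon attacked first. The cycloaddition may therefore be slower than thermal O-to-C silyl migration or adventitious hydrolysis of the ketene acetal, and unchanged pyrone would be recovered. The fallback abandons the pyrone; it sets out from 3 and comes back at 14.
- The sodium enolate of 3 (NaH, THF, 0 °C) is C-acylated with diketene to benzyl 2-hexanoyl-3,5-dioxohexanoate F1.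
- Under continued base treatment F1 should close by aldol condensation of its terminal methyl ketone onto the hexanoyl carbonyl and aromatize to benzyl 2,4-dihydroxy-6-pentylbenzoate F2.
- The free, non-chelated C4 hydroxyl is allylated selectively (allyl bromide, K2CO3, acetone) to benzyl 2-hydroxy-6-pentyl-4-(prop-2-en-1-yloxy)benzoate F3.
- The hydrogen-bonded C2 hydroxyl is then methylated (MeI, K2CO3, DMF, 50 °C) to benzyl 2-methoxy-6-pentyl-4-(prop-2-en-1-yloxy)benzoate F4.
- The allyl group is removed with Pd(PPh3)4 (zerovalent palladium) and morpholine in THF to give 14.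

Step 2. The hydroxypyrone may be acylated again by malonyl dichloride (annulation to a pyranopyrandione), or the benzyl ester may be cleaved by the hydrogen chloride released. The fallback builds the same ring stepwise; it sets out from 3 and comes back at 6.
- The magnesium enolate of 3 (MgCl2, pyridine, CH2Cl2, 0 °C) is C-acylated with methyl 3-chloro-3-oxopropanoate to 1-benzyl 5-methyl 2-hexanoyl-3-oxopentanedioate F5.
- F5 is lactonized through the hexanoyl enol oxygen onto the methyl ester (DBU, toluene, 80 °C, loss of methanol) to give 6.

Step 7. Hydrolysis of the di-ortho-substituted ester may stall, and forcing it, or a warm acidification, may cause decarboxylation of the electron-rich acid. The fallback reverses the order of deprotection and protection; it sets out from 14 and comes back at 17.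
- Hydrogenolysis of 14 (H2, Pd/C, EtOAc) gives 4-hydroxy-2-methoxy-6-pentylbenzoic acid F6.
- The dianion of F6 (NaOH, 2 equiv, aqueous EtOH) is benzylated at the more nucleophilic phenoxide with one equivalent of BnBr, and cold acidification gives 17.

**Further compounds**

F1 | step 5 | benzyl 2-hexanoyl-3,5-dioxohexanoate (racemic, freely enolizing) | CCCCCC(=O)C(C(=O)CC(C)=O)C(=O)OCc1ccccc1
F2 | step 5 | benzyl 2,4-dihydroxy-6-pentylbenzoate | CCCCCc1cc(O)cc(O)c1C(=O)OCc1ccccc1
F3 | step 5 | benzyl 2-hydroxy-6-pentyl-4-(prop-2-en-1-yloxy)benzoate | CCCCCc1cc(OCC=C)cc(O)c1C(=O)OCc1ccccc1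
F4 | step 5 | benzyl 2-methoxy-6-pentyl-4-(prop-2-en-1-yloxy)benzoate | CCCCCc1cc(OCC=C)cc(OC)c1C(=O)OCc1ccccc1
F5 | step 2 | 1-benzyl 5-methyl 2-hexanoyl-3-oxopentanedioate (racemic, freely enolizing) | CCCCCC(=O)C(C(=O)CC(=O)OC)C(=O)OCc1ccccc1
F6 | step 7 | 4-hydroxy-2-methoxy-6-pentylbenzoic acid | CCCCCc1cc(O)cc(OC)c1C(=O)O
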